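Assumption: the SMILES is taken at face value. By CIP rules its carbinol carbon is S, and the alkenes are 5E,7E,14Z (prostanoid numbering, used below for atom labels C5–C13).

**Retrosynthetic overview**
- The C8=C7–C6=C5 dienylidene is unmasked at the end by redox-neutral isomerisation of a C8-alkynyl group (alkyne → allenone → E,E-dienone).
- The cyclopentenone, the only ring formed, comes from a catalytic asymmetric oxa-Piancatelli rearrangement of a fully substituted 2-furyl propargylic carbinol. The furan is dearomatised and the 4π-electrocyclisation sets the tertiary carbinol.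
- The carbinol comes from 3-chloro-5-[(Z)-oct-2-enyl]furfural and methyl hept-6-ynoate.
- The aldehyde comes from furfural by two α-amino-alkoxide-directed lithiations: C3 chlorination, then C5 allylation with (Z)-1-bromooct-2-ene.

**Route**

Step 1
Reactants: 1 furfural (furan-2-carbaldehyde)
Product: 5 3-chlorofuran-2-carbaldehyde, via lithium amino alkoxide 2 (not isolated), via C3-lithio amino alkoxide 3 (not isolated), via 3-chloro amino alkoxide 4 (not isolated)
Conditions: Me2NCH2CH2NHMe, n-BuLi, THF, −78 °C; add 1; n-BuLi (2 equiv), −78 → −20 °C; C2Cl6, −78 °C → rt; H2O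
Reagents that add atoms: hexachloroethane, ClC(Cl)(Cl)C(Cl)(Cl)Cl
Why: Comins α-amino-alkoxide-directed ortho-lithiation: the in-situ diamine adduct masks the aldehyde and its chelating arm delivers n-BuLi to C3, the aryllithium is chlorinated by C2Cl6, and aqueous collapse of the hemiaminal returns the aldehyde.

Step 2
Reactants: 6 (Z)-oct-2-en-1-ol
Product: 7 (Z)-1-bromooct-2-ene
Conditions: CBr4, PPh3, CH2Cl2, 0 °C
Reagents that add atoms: carbon tetrabromide, BrC(Br)(Br)Br
Why: Appel bromination is an SN2 displacement at the primary allylic carbon, so the Z-alkene is retained.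

Step 3
Reactants: 5 3-chlorofuran-2-carbaldehyde; 7 (Z)-1-bromooct-2-ene
Product: 11 3-chloro-5-[(2Z)-oct-2-en-1-yl]furan-2-carbaldehyde, via lithium piperazinyl alkoxide 8 (not isolated), via C5-lithio alkoxide 9 (not isolated), via C5-octenyl alkoxide 10 (not isolated)
Conditions: N-methylpiperazine, n-BuLi, THF, −78 °C; add 5; n-BuLi (1.1 equiv), −78 → −30 °C; 7, −78 → 0 °C; H2O
Reagents that add atoms: none
Why: In-situ α-amino-alkoxide protection (Comins) followed by α-lithiation at C5, the only free and most acidic furan position, and direct SN2 alkylation of the furyllithium by the primary allylic bromide, which keeps the Z-geometry because no π-allyl metal species is involved.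

Step 4
Reactants: 11 3-chloro-5-[(2Z)-oct-2-en-1-yl]furan-2-carbaldehyde; 12 methyl hept-6-ynoate
Product: 15 methyl 8-[3-chloro-5-[(2Z)-oct-2-en-1-yl]furan-2-yl]-8-hydroxyoct-6-ynoate (racemic at the carbinol carbon), via methylzinc acetylide 13 (not isolated), via zinc alkoxide 14 (not isolated)
Conditions: 12 (2 equiv), Me2Zn (2 equiv), toluene, 0 °C → rt; add 11, rt; H2O
Reagents that add atoms: none
Why: Me2Zn-mediated alkynylation of an aldehyde: the alkynylzinc transfers its alkynyl group in preference to methyl and leaves the methyl ester alone, and the racemic carbinol centre does not matter because it is ionised in step 5.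

Step 5
Reactants: 15 methyl 8-[3-chloro-5-[(2Z)-oct-2-en-1-yl]furan-2-yl]-8-hydroxyoct-6-ynoate
Product: 18 methyl 7-[(1R,2R)-4-chloro-2-hydroxy-2-[(2Z)-oct-2-en-1-yl]-5-oxocyclopent-3-en-1-yl]hept-6-ynoate, via dihydrofuranol 16 (not isolated), via hydroxypentadienyl cation 17 (not isolated)
Conditions: TRIP N-triflylphosphoramide (10 mol %, enantiomer chosen for the configuration of 18), H2O (5 equiv), PhCl, 40 °C
Reagents that add atoms: water, O
Why: Proposed new method: the chiral acid ionises the furfuryl–propargyl alcohol to a furanoxocarbenium ion, water adds at the octenyl-bearing furan carbon to give 16, ring-opening gives the 2-chloro-1,4-dihydroxypentadienyl cation 17, and its conrotatory 4π-electrocyclisation inside the chiral contact ion pair sets the tertiary carbinol (the alkynyl-bearing centre, trans to OH, is transient and erased in step 6); the closest known reaction types are the ZnCl2-mediated Piancatelli rearrangement of 5-methyl-2-furylcarbinols to 4-hydroxy-4-methylcyclopentenones and the chiral phosphoric acid / N-triflylphosphoramide-catalysed enantioselective aza-Piancatelli rearrangement, and the catalyst enantiomer that leads to the drawn configuration is assigned from the first run.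

Step 6
Reactants: 18 methyl 7-[(1R,2R)-4-chloro-2-hydroxy-2-[(2Z)-oct-2-en-1-yl]-5-oxocyclopent-3-en-1-yl]hept-6-ynoate
Product: 20 methyl (5E,7E)-7-[(2S)-4-chloro-2-hydroxy-2-[(2Z)-oct-2-en-1-yl]-5-oxocyclopent-3-en-1-ylidene]hept-5-enoate (target), via allenone 19 (not isolated)
Conditions: Et3N (0.2 equiv), toluene, rt; then PPh3 (0.2 equiv), 40 °C
Reagents that add atoms: none
Why: Amine-mediated propargyl–allenyl isomerisation of the α-alkynyl ketone gives conjugated allenone 19, and phosphine-catalysed allenone → 2,4-dienone isomerisation (Trost–Lu) then gives the thermodynamic 5E,7E dienone, with the carbinol centre untouched because once C8 is sp2 neither retro-aldol nor E1cB loss of the hydroxyl is possible.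

**Compound list**

1 | furfural (furan-2-carbaldehyde) | O=Cc1ccco1 | starting material
2 | lithium {[2-(dimethylamino)ethyl](methyl)amino}(furan-2-yl)methanolate (racemic) | [Li]OC(c1ccco1)N(C)CCN(C)C | intermediate
3 | lithium {[2-(dimethylamino)ethyl](methyl)amino}(3-lithiofuran-2-yl)methanolate (racemic) | [Li]OC(c1occc1[Li])N(C)CCN(C)C | intermediate
4 | lithium (3-chlorofuran-2-yl){[2-(dimethylamino)ethyl](methyl)amino}methanolate (racemic) | [Li]OC(c1occc1Cl)N(C)CCN(C)C | intermediate
5 | 3-chlorofuran-2-carbaldehyde | O=Cc1occc1Cl | intermediate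
6 | (Z)-oct-2-en-1-ol | CCCCC/C=C\CO | starting material
7 | (Z)-1-bromooct-2-ene | CCCCC/C=C\CBr | intermediate
8 | lithium (3-chlorofuran-2-yl)(4-methylpiperazin-1-yl)methanolate (racemic) | [Li]OC(c1occc1Cl)N1CCN(C)CC1 | intermediate
9 | lithium (3-chloro-5-lithiofuran-2-yl)(4-methylpiperazin-1-yl)methanolate (racemic) | [Li]OC(c1oc([Li])cc1Cl)N1CCN(C)CC1 | intermediate
10 | lithium {3-chloro-5-[(2Z)-oct-2-en-1-yl]furan-2-yl}(4-methylpiperazin-1-yl)methanolate (racemic) | CCCCC/C=C\Cc1cc(Cl)c(C(O[Li])N2CCN(C)CC2)o1 | intermediate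
11 | 3-chloro-5-[(2Z)-oct-2-en-1-yl]furan-2-carbaldehyde | CCCCC/C=C\Cc1cc(Cl)c(C=O)o1 | intermediate
12 | methyl hept-6-ynoate | C#CCCCCC(=O)OC | starting material
13 | methyl(7-methoxy-7-oxohept-1-yn-1-yl)zinc | C[Zn]C#CCCCCC(=O)OC | intermediate
14 | methylzinc alkoxide of carbinol 15 (racemic) | CCCCC/C=C\Cc1cc(Cl)c(C(O[Zn]C)C#CCCCCC(=O)OC)o1 | intermediate
15 | methyl 8-[3-chloro-5-[(2Z)-oct-2-en-1-yl]furan-2-yl]-8-hydroxyoct-6-ynoate (racemic) | CCCCC/C=C\Cc1cc(Cl)c(C(O)C#CCCCCC(=O)OC)o1 | intermediate
16 | methyl 8-[3-chloro-5-hydroxy-5-[(2Z)-oct-2-en-1-yl]furan-2(5H)-ylidene]oct-6-ynoate (hemiketal, stereoisomer mixture) | CCCCC/C=C\CC1(O)C=C(Cl)C(=CC#CCCCCC(=O)OC)O1 | intermediate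
17 | U-shaped 2-chloro-1,4-dihydroxypentadienyl cation bearing the octenyl group at C1 and the alkynyl chain at C5 (ion pair with the catalyst anion) | CCCCC/C=C\CC(O)=CC(Cl)=C(O)[CH+]C#CCCCCC(=O)OC | intermediate
18 | methyl 7-[(1R,2R)-4-chloro-2-hydroxy-2-[(2Z)-oct-2-en-1-yl]-5-oxocyclopent-3-en-1-yl]hept-6-ynoate (OH and alkynyl trans) | CCCCC/C=C\C[C@]1(O)C=C(Cl)C(=O)[C@@H]1C#CCCCCC(=O)OC | intermediate
19 | methyl 7-[(2S)-4-chloro-2-hydroxy-2-[(2Z)-oct-2-en-1-yl]-5-oxocyclopent-3-en-1-ylidene]hept-6-enoate (allenone, mixture of allene axial isomers) | CCCCC/C=C\C[C@]1(O)C=C(Cl)C(=O)C1=C=CCCCCC(=O)OC | intermediate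
20 | methyl (5E,7E)-7-[(2S)-4-chloro-2-hydroxy-2-[(2Z)-oct-2-en-1-yl]-5-oxocyclopent-3-en-1-ylidene]hept-5-enoate | CCCCC/C=C\C[C@]1(O)C=C(Cl)C(=O)/C1=C/C=C/CCCC(=O)OC | target

**Totals**
Total step count: 6. Longest linear sequence: 5 steps (1 → 5 → 11 → 15 → 18 → 20); step 2 is a one-step side branch.

**Steps most likely to fail, with fallbacks**

Step 5 is the riskiest. The substrate class is new on three counts (alkynyl carbinol, 3-chloro substituent, quaternary centre), Meyer–Schuster-type hydration of the propargylic cation can compete, and the enantiocontrol is unproven. The fallback sets out from 15 and comes back at 18. The rearrangement is run without a chiral catalyst under the Lewis-acid conditions established for 5-alkyl-2-furylcarbinols (ZnCl2 or Dy(OTf)3, aqueous dioxane, 60–80 °C). This gives the racemic trans-cyclopentenone, that is 18 together with its mirror image methyl 7-[(1S,2S)-4-chloro-2-hydroxy-2-[(2Z)-oct-2-en-1-yl]-5-oxocyclopent-3-en-1-yl]hept-6-ynoate F1. Compound 18 is then taken by preparative chiral SFC, so the stereochemistry comes from resolution rather than from the electrocyclisation. If the alkynyl carbinol itself will not rearrange, the dienyl-carbinol detour described for step 6 replaces it.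

Step 6 is next. The substrate is a base-sensitive β-hydroxy ketone (retro-aldol or E1cB loss of the hydroxyl before C8 becomes sp2), the phosphine may add to the chloroenone or promote γ-oxacyclisation, and 7E/7Z control rests on thermodynamics. The fallback sets out from 15 and comes back at 20. It moves the alkyne-to-diene isomerisation upstream, onto a robust aryl ynone. MnO2 oxidation of 15 gives the ynone methyl 8-[3-chloro-5-[(2Z)-oct-2-en-1-yl]furan-2-yl]-8-oxooct-6-ynoate F2. Isomerisation with catalytic PPh3 in toluene at 80 °C gives the dienone methyl (4E,6E)-8-[3-chloro-5-[(2Z)-oct-2-en-1-yl]furan-2-yl]-8-oxoocta-4,6-dienoate F3. Luche reduction (NaBH4, CeCl3, MeOH) gives the dienyl carbinol methyl (4E,6E)-8-[3-chloro-5-[(2Z)-oct-2-en-1-yl]furan-2-yl]-8-hydroxyocta-4,6-dienoate F4. The same chiral-acid Piancatelli rearrangement (catalyst enantiomer chosen for the configuration of F5) gives methyl (4E,6E)-7-[(1R,2R)-4-chloro-2-hydroxy-2-[(2Z)-oct-2-en-1-yl]-5-oxocyclopent-3-en-1-yl]hepta-4,6-dienoate F5. A catalytic amine base (DBU, CH2Cl2, 0 °C) then moves the diene into conjugation through the extended enolate, giving 20.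

Step 1 is third. C3 selectivity depends on chelation overriding the intrinsically more acidic C5–H, and the 3-lithiofuran is thermally fragile. The fallback sets out from 1 and comes back at 5, using a blocking group. Furfural is first silylated at C5 (N-methylpiperazine/n-BuLi protection, n-BuLi, Me3SiCl) to 5-(trimethylsilyl)furan-2-carbaldehyde F6. The diamine-directed lithiation with C2Cl6 quench, now with C3 as the only accessible site, gives 3-chloro-5-(trimethylsilyl)furan-2-carbaldehyde F7. Protodesilylation with TBAF in wet THF returns 5.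

**Further compounds**

F1 | step 5 | methyl 7-[(1S,2S)-4-chloro-2-hydroxy-2-[(2Z)-oct-2-en-1-yl]-5-oxocyclopent-3-en-1-yl]hept-6-ynoate | CCCCC/C=C\C[C@@]1(O)C=C(Cl)C(=O)[C@H]1C#CCCCCC(=O)OC
F2 | step 6 | methyl 8-[3-chloro-5-[(2Z)-oct-2-en-1-yl]furan-2-yl]-8-oxooct-6-ynoate | CCCCC/C=C\Cc1cc(Cl)c(C(=O)C#CCCCCC(=O)OC)o1
F3 | step 6 | methyl (4E,6E)-8-[3-chloro-5-[(2Z)-oct-2-en-1-yl]furan-2-yl]-8-oxoocta-4,6-dienoate | CCCCC/C=C\Cc1cc(Cl)c(C(=O)/C=C/C=C/CCC(=O)OC)o1
F4 | step 6 | methyl (4E,6E)-8-[3-chloro-5-[(2Z)-oct-2-en-1-yl]furan-2-yl]-8-hydroxyocta-4,6-dienoate (racemic) | CCCCC/C=C\Cc1cc(Cl)c(C(O)/C=C/C=C/CCC(=O)OC)o1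
F5 | step 6 | methyl (4E,6E)-7-[(1R,2R)-4-chloro-2-hydroxy-2-[(2Z)-oct-2-en-1-yl]-5-oxocyclopent-3-en-1-yl]hepta-4,6-dienoate | CCCCC/C=C\C[C@]1(O)C=C(Cl)C(=O)[C@@H]1/C=C/C=C/CCC(=O)OC
F6 | step 1 | 5-(trimethylsilyl)furan-2-carbaldehyde | C[Si](C)(C)c1ccc(C=O)o1
F7 | step 1 | 3-chloro-5-(trimethylsilyl)furan-2-carbaldehyde | C[Si](C)(C)c1cc(Cl)c(C=O)o1
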